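**Plan**

1. Ring numbering is O1, C2 (quaternary), C3, C4, C5=C6, C7. The retrosynthesis cuts, in order: the aryl–carbonyl bond (aryllithium + Weinreb amide); the C6–side-chain bond (Negishi coupling of a 6-bromo-oxepene); then C5–C6 and C6–C7 together, which removes C6 as a dibromocarbene carbon and leaves a 3,4-dihydro-2H-pyran with C5 bonded to C7.
2. Enabling feature: the arc C5=C6–C7H2–O1 of the seven-membered ring is the enol ether C5=C7–O1 of a six-membered dihydropyran with one carbon, C6, wedged between C5 and C7. That carbon also carries the side chain, so a halocarbene insertion enlarges the ring and leaves the coupling handle in one operation.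
3. The dihydropyran is cut further at C7 (hydroformylation carbon, lactol dehydration) and at C2–C3 (allylation of the D-malic acid dioxolanone).
4. Forward: dioxolanone, allylation, Weinreb amide, methanolysis, hydroformylation (closes the six-membered lactol), dehydration, one-carbon enlargement to the oxepene, C7 reduction, Negishi coupling, saponification, aryl ketone, global deprotection. The side-chain bromide (two steps) and bis-MOM hydroquinone (one step) are made separately.
5. Stereochemistry: C2 (R) is the carbinol carbon of D-malic acid, alkylated with retention through the cis tert-butyl dioxolanone and quaternary (non-enolisable) from then on. The E-alkene comes from E-selective SeO2 oxidation of a gem-dimethyl alkene.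

Key step: step 7

Remark: lactol, acetal and cyclopropane epimers are carried as mixtures because each converges later; 5-bromo-2-methylpent-2-ene is taken as a purchasable starting material.

Step 1
Reactants: 1 D-malic acid
Product: 2 2-[(2R,4R)-2-tert-butyl-5-oxo-1,3-dioxolan-4-yl]acetic acid (cis)
Conditions: t-BuCHO (2 equiv), p-TsOH·H2O (cat.), H2SO4 (cat.), pentane, reflux, Dean–Stark; recrystallisation
Reagents that add atoms: pivalaldehyde, CC(C)(C)C=O
Why: Acid-catalysed acetalisation of the α-hydroxy acid unit (dioxolanone formation for self-regeneration of stereocentres) should close the five-membered acylal, with the new acetal centre settling cis to the acetic acid arm under thermodynamic control from the malic acid centre and the cis isomer being purified by crystallisation.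

Step 2
Reactants: 2 2-[(2R,4R)-2-tert-butyl-5-oxo-1,3-dioxolan-4-yl]acetic acid; 3 allyl bromide
Product: 5 2-[(2R,4R)-2-tert-butyl-5-oxo-4-(prop-2-en-1-yl)-1,3-dioxolan-4-yl]acetic acid, via dilithium enolate 4 (not isolated)
Conditions: LiHMDS (2.2 equiv), THF, −78 °C; 3 (1.5 equiv), −78 → −20 °C; aq. HCl work-up
Reagents that add atoms: allyl bromide (3), C=CCBr
Why: Dioxolanone enolate alkylation: the planar enolate is shielded on one face by the tert-butyl group, so the allyl group should enter trans to it, on the face the hydrogen occupied, creating the quaternary centre (the future C2, R) with net retention.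

Step 3
Reactants: 5 2-[(2R,4R)-2-tert-butyl-5-oxo-4-(prop-2-en-1-yl)-1,3-dioxolan-4-yl]acetic acid
Product: 7 2-[(2R,4R)-2-tert-butyl-5-oxo-4-(prop-2-en-1-yl)-1,3-dioxolan-4-yl]-N-methoxy-N-methylacetamide, via acyl imidazolide 6 (not isolated)
Conditions: CDI (1.1 equiv), CH2Cl2, 0 °C → rt; MeNH(OMe)·HCl (1.3 equiv), rt
Reagents that add atoms: N,O-dimethylhydroxylamine hydrochloride, CNOC.Cl
Why: Weinreb amide synthesis by CDI activation and aminolysis should act only on the unhindered side-chain acid, since the dioxolanone carbonyl sits on a quaternary carbon and the amine is a weak nucleophile.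

Step 4
Reactants: 7 2-[(2R,4R)-2-tert-butyl-5-oxo-4-(prop-2-en-1-yl)-1,3-dioxolan-4-yl]-N-methoxy-N-methylacetamide
Product: 8 methyl (2R)-2-hydroxy-2-[2-(methoxy(methyl)amino)-2-oxoethyl]pent-4-enoate
Conditions: NaOMe (0.2 equiv), MeOH, 0 °C → rt; AcOH quench
Reagents that add atoms: methanol, CO
Why: Methoxide-catalysed transesterification of the activated acylal lactone should give the methyl ester and release pivalaldehyde from the resulting hemiacetal, freeing the tertiary alcohol without touching the quaternary centre or the less electrophilic Weinreb amide.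

Step 5
Reactants: 8 methyl (2R)-2-hydroxy-2-[2-(methoxy(methyl)amino)-2-oxoethyl]pent-4-enoate
Product: 10 methyl (2R)-6-hydroxy-2-[2-(methoxy(methyl)amino)-2-oxoethyl]oxane-2-carboxylate (C6 epimers), via open-chain hydroxy aldehyde 9 (not isolated)
Conditions: Rh(acac)(CO)2 (1 mol%), BiPhePhos (2 mol%), CO/H2 (1:1, 10 bar), toluene, 60 °C
Reagents that add atoms: carbon monoxide, [C-]#[O+]
Why: Linear-selective Rh/bisphosphite hydroformylation of the terminal alkene (branched insertion is disfavoured next to the quaternary carbon) gives the δ-hydroxy aldehyde, which should close spontaneously to the six-membered lactol, helped by the Thorpe–Ingold effect of the fully substituted carbinol carbon.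

Step 6
Reactants: 10 methyl (2R)-6-hydroxy-2-[2-(methoxy(methyl)amino)-2-oxoethyl]oxane-2-carboxylate
Product: 12 methyl (2R)-2-[2-(methoxy(methyl)amino)-2-oxoethyl]-3,4-dihydro-2H-pyran-2-carboxylate, via anomeric mesylate 11 (not isolated)
Conditions: MsCl (1.5 equiv), Et3N (5 equiv), CH2Cl2, −20 °C → reflux
Reagents that add atoms: none
Why: Lactol dehydration by anomeric sulfonylation and amine-induced β-elimination, the method that turns 2-deoxy lactols into glycals, should give the enol ether, triethylamine being too weak to enolise the amide.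

Step 7
Reactants: 12 methyl (2R)-2-[2-(methoxy(methyl)amino)-2-oxoethyl]-3,4-dihydro-2H-pyran-2-carboxylate; 13 bromoform
Product: 15 methyl (2R)-6-bromo-7-methoxy-2-[2-(methoxy(methyl)amino)-2-oxoethyl]-2,3,4,7-tetrahydrooxepine-2-carboxylate (C7 epimers), via dibromocyclopropane 14 (not isolated)
Conditions: 13 (3 equiv), KOt-Bu (2.5 equiv, portionwise), hexane/toluene, −20 → 0 °C; filter, concentrate cold; AgOTf (1.5 equiv), 2,6-lutidine (2 equiv), MeOH, 0 °C → rt, dark
Reagents that add atoms: bromoform (13), BrC(Br)Br; methanol, CO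
Why: tert-Butoxide converts bromoform by α-elimination into singlet dibromocarbene, which adds in a concerted [2+1] manner to the enol ether C5=C7 of 12 to give the 2-oxabicyclo[4.1.0]heptane 14; silver(I) then removes the endo bromide while the shared C5–C7 bond opens in a disrotatory sense, and the 2-bromoallyl cation, held as the O1=C7 oxocarbenium ion, is trapped by methanol at C7. The closest known reaction type is dihalocarbene cyclopropanation of dihydropyrans and glycals followed by silver- or base-promoted solvolytic ring enlargement to 2-alkoxy-3-halo-oxepenes. Only the three-membered ring is closed (cheletropic [2+1] addition); the seven-membered ring is not cyclised but arises by electrocyclic cleavage of the bond common to the six- and three-membered rings, so no medium-ring closure has to be paid for. The ring-fusion centres of 14 and the acetal centre C7 of 15 are uncontrolled and need no control, since both cyclopropane diastereomers give the same cation and C7 becomes CH2 in step 8, while the quaternary C2 is remote and untouched. The step needs attack on the enol ether alone (it is the only electron-rich π-bond, and bromoform is far more acidic than the amide α-CH2, so the alkoxide is spent on carbene formation and not on β-elimination of the ring oxygen), loss of the endo bromide (the only opening that keeps the ring alkene cis) and methanol capture at C7 and not C5 (the ring oxygen localises the charge there). The bromine left on C6 is the handle for the side chain.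

Step 8
Reactants: 15 methyl (2R)-6-bromo-7-methoxy-2-[2-(methoxy(methyl)amino)-2-oxoethyl]-2,3,4,7-tetrahydrooxepine-2-carboxylate
Product: 16 methyl (2R)-6-bromo-2-[2-(methoxy(methyl)amino)-2-oxoethyl]-2,3,4,7-tetrahydrooxepine-2-carboxylate
Conditions: Et3SiH (3 equiv), BF3·OEt2 (1.5 equiv, Lewis acid, not consumed), CH2Cl2, −78 → −30 °C
Reagents that add atoms: none
Why: Ionic hydrogenation of the mixed acetal: Lewis-acid ionisation regenerates the oxocarbenium ion and the silane should deliver hydride to C7, the carbon next to oxygen, as in Ferrier-type reductions of 2,3-unsaturated glycosides, so both C7 epimers converge on CH2 and the C5=C6 bromoalkene stays in place.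

Step 9
Reactants: 17 5-bromo-2-methylpent-2-ene
Product: 18 (2E)-5-bromo-2-methylpent-2-en-1-ol
Conditions: SeO2 (0.3 equiv), t-BuOOH (2 equiv), salicylic acid (cat.), CH2Cl2, 0 °C → rt
Reagents that add atoms: selenium dioxide, O=[Se]=O; tert-butyl hydroperoxide, CC(C)(C)OO
Why: Catalytic SeO2 allylic oxidation (ene reaction at the more substituted alkene terminus, then [2,3]-sigmatropic shift) should hydroxylate the methyl group trans to the chain, which sets the E geometry of the target's side-chain alkene.

Step 10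
Reactants: 18 (2E)-5-bromo-2-methylpent-2-en-1-ol
Product: 19 tert-butyl{[(2E)-5-bromo-2-methylpent-2-en-1-yl]oxy}dimethylsilane
Conditions: TBSCl (1.2 equiv), imidazole (2 equiv), CH2Cl2, 0 °C → rt
Reagents that add atoms: tert-butyldimethylsilyl chloride, CC(C)(C)[Si](C)(C)Cl
Why: Imidazole-promoted silylation of the primary alcohol should be clean, and the silyl ether tolerates zinc insertion, hydroxide and aryllithium and falls in the final acid step.

Step 11
Reactants: 16 methyl (2R)-6-bromo-2-[2-(methoxy(methyl)amino)-2-oxoethyl]-2,3,4,7-tetrahydrooxepine-2-carboxylate; 19 tert-butyl{[(2E)-5-bromo-2-methylpent-2-en-1-yl]oxy}dimethylsilane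
Product: 21 methyl (2R)-6-[(3E)-5-{[tert-butyl(dimethyl)silyl]oxy}-4-methylpent-3-en-1-yl]-2-[2-(methoxy(methyl)amino)-2-oxoethyl]-2,3,4,7-tetrahydrooxepine-2-carboxylate, via alkylzinc bromide 20 (not isolated)
Conditions: 19 (1.6 equiv), Zn dust (2.5 equiv), I2 (5 mol%), DMA, 70 °C; then 16, PdCl2(dppf) (5 mol%), THF, 50 °C
Reagents that add atoms: none
Why: Iodine-activated zinc inserts into the primary C–Br bond, and the Negishi sp2–sp3 coupling of the resulting alkylzinc with the alkenyl bromide should proceed with retention of both alkene geometries and without touching the ester, Weinreb amide or silyl ether, the bidentate ligand limiting β-hydride elimination.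

Step 12
Reactants: 21 methyl (2R)-6-[(3E)-5-{[tert-butyl(dimethyl)silyl]oxy}-4-methylpent-3-en-1-yl]-2-[2-(methoxy(methyl)amino)-2-oxoethyl]-2,3,4,7-tetrahydrooxepine-2-carboxylate
Product: 22 (2R)-6-[(3E)-5-{[tert-butyl(dimethyl)silyl]oxy}-4-methylpent-3-en-1-yl]-2-[2-(methoxy(methyl)amino)-2-oxoethyl]-2,3,4,7-tetrahydrooxepine-2-carboxylic acid
Conditions: LiOH·H2O (3 equiv), THF/MeOH/H2O (3:1:1), rt; 1 M HCl to pH 4, 0 °C
Reagents that add atoms: lithium hydroxide, [Li+].[OH-]
Why: Saponification of the α-alkoxy methyl ester should outrun attack on the Weinreb amide and the silyl ether at room temperature, and it unmasks the acid whose carboxylate protects this carbonyl in step 14.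

Step 13
Reactants: 23 hydroquinone
Product: 24 1,4-bis(methoxymethoxy)benzene
Conditions: MOMCl (2.6 equiv), i-Pr2NEt (3 equiv), CH2Cl2, 0 °C → rt
Reagents that add atoms: chloromethyl methyl ether, COCCl
Why: Double O-alkylation of the phenols installs acetal ethers that both protect the hydroquinone and direct ortho-lithiation.

Step 14
Reactants: 22 (2R)-6-[(3E)-5-{[tert-butyl(dimethyl)silyl]oxy}-4-methylpent-3-en-1-yl]-2-[2-(methoxy(methyl)amino)-2-oxoethyl]-2,3,4,7-tetrahydrooxepine-2-carboxylic acid; 24 1,4-bis(methoxymethoxy)benzene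
Product: 27 (2R)-2-{2-[2,5-bis(methoxymethoxy)phenyl]-2-oxoethyl}-6-[(3E)-5-{[tert-butyl(dimethyl)silyl]oxy}-4-methylpent-3-en-1-yl]-2,3,4,7-tetrahydrooxepine-2-carboxylic acid, via aryllithium 25 (not isolated), via dilithium tetrahedral adduct 26 (not isolated)
Conditions: 24 (2.8 equiv), n-BuLi (2.6 equiv), THF, 0 °C, 1 h; then 22 in THF, −78 → −30 °C; aq. NH4Cl, then dilute HCl to pH 4
Reagents that add atoms: none
Why: Directed ortho-lithiation gives the aryllithium, whose first equivalent deprotonates the acid and whose second adds to the Weinreb amide to form an N,O-chelated tetrahedral adduct that should persist until work-up (Weinreb ketone synthesis), the lithium carboxylate being too electron-rich to be attacked at low temperature.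

Step 15
Reactants: 27 (2R)-2-{2-[2,5-bis(methoxymethoxy)phenyl]-2-oxoethyl}-6-[(3E)-5-{[tert-butyl(dimethyl)silyl]oxy}-4-methylpent-3-en-1-yl]-2,3,4,7-tetrahydrooxepine-2-carboxylic acid
Product: 28 (2R)-2-[2-(2,5-dihydroxyphenyl)-2-oxoethyl]-6-[(3E)-5-hydroxy-4-methylpent-3-en-1-yl]-2,3,4,7-tetrahydrooxepine-2-carboxylic acid (CNP0570804.1)
Conditions: 3 M aq. HCl/THF (1:4), rt → 35 °C
Reagents that add atoms: none
Why: Aqueous acid hydrolysis should cleave both aryl MOM acetals (the one ortho to the ketone first) and the primary silyl ether in one operation, without an alcohol solvent that could esterify the acid and without any acidic hydrogen at C2.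

**Compound list**

1 | D-malic acid, (R)-2-hydroxybutanedioic acid | OC(=O)C[C@@H](O)C(=O)O | starting material
2 | 2-[(2R,4R)-2-tert-butyl-5-oxo-1,3-dioxolan-4-yl]acetic acid | CC(C)(C)[C@@H]1O[C@H](CC(=O)O)C(=O)O1 | intermediate
3 | allyl bromide | C=CCBr | starting material
4 | dilithium enolate carboxylate of 2 | CC(C)(C)[C@@H]1OC(CC(=O)[O-])=C([O-])O1.[Li+].[Li+] | intermediate
5 | 2-[(2R,4R)-2-tert-butyl-5-oxo-4-(prop-2-en-1-yl)-1,3-dioxolan-4-yl]acetic acid | CC(C)(C)[C@@H]1O[C@@](CC(=O)O)(CC=C)C(=O)O1 | intermediate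
6 | 1-{[(2R,4R)-2-tert-butyl-5-oxo-4-(prop-2-en-1-yl)-1,3-dioxolan-4-yl]acetyl}imidazole | CC(C)(C)[C@@H]1O[C@@](CC(=O)n2ccnc2)(CC=C)C(=O)O1 | intermediate
7 | 2-[(2R,4R)-2-tert-butyl-5-oxo-4-(prop-2-en-1-yl)-1,3-dioxolan-4-yl]-N-methoxy-N-methylacetamide | CC(C)(C)[C@@H]1O[C@@](CC(=O)N(C)OC)(CC=C)C(=O)O1 | intermediate
8 | methyl (2R)-2-hydroxy-2-[2-(methoxy(methyl)amino)-2-oxoethyl]pent-4-enoate | C=CC[C@@](CC(=O)N(C)OC)(C(=O)OC)O | intermediate
9 | methyl (2R)-2-hydroxy-2-[2-(methoxy(methyl)amino)-2-oxoethyl]-6-oxohexanoate | O=CCCC[C@@](CC(=O)N(C)OC)(C(=O)OC)O | intermediate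
10 | methyl (2R)-6-hydroxy-2-[2-(methoxy(methyl)amino)-2-oxoethyl]oxane-2-carboxylate (C6 epimers) | OC1CCC[C@@](CC(=O)N(C)OC)(C(=O)OC)O1 | intermediate
11 | methyl (2R)-6-(methanesulfonyloxy)-2-[2-(methoxy(methyl)amino)-2-oxoethyl]oxane-2-carboxylate | CS(=O)(=O)OC1CCC[C@@](CC(=O)N(C)OC)(C(=O)OC)O1 | intermediate
12 | methyl (2R)-2-[2-(methoxy(methyl)amino)-2-oxoethyl]-3,4-dihydro-2H-pyran-2-carboxylate | C1=CCC[C@@](CC(=O)N(C)OC)(C(=O)OC)O1 | intermediate
13 | bromoform | BrC(Br)Br | starting material
14 | methyl (3R)-7,7-dibromo-3-[2-(methoxy(methyl)amino)-2-oxoethyl]-2-oxabicyclo[4.1.0]heptane-3-carboxylate (ring-fusion diastereomers) | BrC1(Br)C2CC[C@@](CC(=O)N(C)OC)(C(=O)OC)OC12 | intermediate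
15 | methyl (2R)-6-bromo-7-methoxy-2-[2-(methoxy(methyl)amino)-2-oxoethyl]-2,3,4,7-tetrahydrooxepine-2-carboxylate (C7 epimers) | BrC1=CCC[C@@](CC(=O)N(C)OC)(C(=O)OC)OC1OC | intermediate
16 | methyl (2R)-6-bromo-2-[2-(methoxy(methyl)amino)-2-oxoethyl]-2,3,4,7-tetrahydrooxepine-2-carboxylate | BrC1=CCC[C@@](CC(=O)N(C)OC)(C(=O)OC)OC1 | intermediate
17 | 5-bromo-2-methylpent-2-ene | CC(C)=CCCBr | starting material
18 | (2E)-5-bromo-2-methylpent-2-en-1-ol | C/C(=C\CCBr)CO | intermediate
19 | tert-butyl{[(2E)-5-bromo-2-methylpent-2-en-1-yl]oxy}dimethylsilane | C/C(=C\CCBr)CO[Si](C)(C)C(C)(C)C | intermediate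
20 | bromo[(3E)-5-{[tert-butyl(dimethyl)silyl]oxy}-4-methylpent-3-en-1-yl]zinc | C/C(=C\CC[Zn]Br)CO[Si](C)(C)C(C)(C)C | intermediate
21 | methyl (2R)-6-[(3E)-5-{[tert-butyl(dimethyl)silyl]oxy}-4-methylpent-3-en-1-yl]-2-[2-(methoxy(methyl)amino)-2-oxoethyl]-2,3,4,7-tetrahydrooxepine-2-carboxylate | C/C(=C\CCC1=CCC[C@@](CC(=O)N(C)OC)(C(=O)OC)OC1)CO[Si](C)(C)C(C)(C)C | intermediate
22 | (2R)-6-[(3E)-5-{[tert-butyl(dimethyl)silyl]oxy}-4-methylpent-3-en-1-yl]-2-[2-(methoxy(methyl)amino)-2-oxoethyl]-2,3,4,7-tetrahydrooxepine-2-carboxylic acid | C/C(=C\CCC1=CCC[C@@](CC(=O)N(C)OC)(C(=O)O)OC1)CO[Si](C)(C)C(C)(C)C | intermediate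
23 | hydroquinone | Oc1ccc(O)cc1 | starting material
24 | 1,4-bis(methoxymethoxy)benzene | COCOc1ccc(OCOC)cc1 | intermediate
25 | [2,5-bis(methoxymethoxy)phenyl]lithium | [Li]c1cc(OCOC)ccc1OCOC | intermediate
26 | dilithium salt of the N,O-chelated tetrahedral adduct of 25 and 22 (carboxylate and aminal alkoxide) | C/C(=C\CCC1=CCC[C@@](CC([O-])(N(C)OC)c2cc(OCOC)ccc2OCOC)(C(=O)[O-])OC1)CO[Si](C)(C)C(C)(C)C.[Li+].[Li+] | intermediate
27 | (2R)-2-{2-[2,5-bis(methoxymethoxy)phenyl]-2-oxoethyl}-6-[(3E)-5-{[tert-butyl(dimethyl)silyl]oxy}-4-methylpent-3-en-1-yl]-2,3,4,7-tetrahydrooxepine-2-carboxylic acid | C/C(=C\CCC1=CCC[C@@](CC(=O)c2cc(OCOC)ccc2OCOC)(C(=O)O)OC1)CO[Si](C)(C)C(C)(C)C | intermediate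
28 | (2R)-2-[2-(2,5-dihydroxyphenyl)-2-oxoethyl]-6-[(3E)-5-hydroxy-4-methylpent-3-en-1-yl]-2,3,4,7-tetrahydrooxepine-2-carboxylic acid | C/C(=C\CCC1=CCC[C@@](CC(=O)c2cc(O)ccc2O)(C(=O)O)OC1)CO | target

**Step count**

Total: 15 steps. Longest linear sequence: 12 steps (steps 1–8, 11, 12, 14, 15, from D-malic acid).

**Steps most likely to fail**

Step 7. Carbene transfer may be slow because the enol ether oxygen is attached to the electron-poor C2. Alkoxide may instead degrade the substrate by β-elimination of the ring oxygen or attack on the ester, and the strained dibromocyclopropane may solvolyse unselectively.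

The fallback closes the oxepene by ring-closing metathesis instead of ring enlargement. It sets out from 2:
- The dianion of 2 is alkylated with 4-iodobut-1-ene (LiHMDS, THF/DMPU, −78 → −20 °C), again trans to the tert-butyl group, to give 2-[(2R,4R)-4-(but-3-en-1-yl)-2-tert-butyl-5-oxo-1,3-dioxolan-4-yl]acetic acid F1.
- CDI and MeNH(OMe)·HCl give the Weinreb amide F2, and NaOMe/MeOH gives the tertiary hydroxy ester F3.
- O-alkylation with 2,3-dibromopropene (NaH, DMF, 0 °C) gives the 2-bromoallyl ether F4.
- Negishi coupling of F4 with the alkylzinc 20 (PdCl2(dppf), THF, 50 °C) gives the diene F5 with a 1,1-disubstituted alkene.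
- Ring-closing metathesis (second-generation Grubbs catalyst, CH2Cl2, 40 °C) joins C5 to C6 with loss of ethylene and returns the route at 21.

Step 14. The aryllithium may deprotonate the CH2 next to the amide, which would open the ring by β-elimination of O1 and erase C2. Addition at the neopentyl-like amide of the poorly soluble lithium carboxylate may also be too slow.

The fallback makes the aryl–carbon bond at the aldehyde oxidation level. It sets out from 22:
- DIBAL-H (2.2 equiv, THF, −78 °C) reduces the Weinreb amide, the aluminium carboxylate being inert, to the aldehyde acid F6.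
- The aryllithium 25 (2.2 equiv, THF, −78 °C) adds to the far more electrophilic aldehyde to give the benzylic alcohol acid F7 as carbinol epimers.
- F7 is oxidised without prior acidification (activated MnO2, CH2Cl2, rt), before it can lactonise, and the route is rejoined at 27.

Step 15. The acid strength needed for the aryl MOM ethers may also cause retro-oxa-Michael opening of the β-alkoxy ketone with reclosure through the ortho phenol, ionisation of the allylic alcohol, or hydroxymethylation of the hydroquinone by liberated formaldehyde.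

The fallback changes the phenol protecting groups to ones that fall under very mild acid. It sets out from 23:
- Dihydropyran and PPTS (CH2Cl2, rt) give 1,4-bis(oxan-2-yloxy)benzene F8.
- Ortho-lithiation (n-BuLi, THF, 0 °C) gives the aryllithium F9.
- Addition of F9 (2.6 equiv) to 22 at −78 °C gives the bis-THP keto acid F10.
- AcOH/THF/H2O (3:1:1, 40 °C) removes both THP acetals and the silyl ether and arrives at 28.

**Further compounds**

F1 | step 7 | 2-[(2R,4R)-4-(but-3-en-1-yl)-2-tert-butyl-5-oxo-1,3-dioxolan-4-yl]acetic acid | CC(C)(C)[C@@H]1O[C@@](CC(=O)O)(CCC=C)C(=O)O1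
F2 | step 7 | 2-[(2R,4R)-4-(but-3-en-1-yl)-2-tert-butyl-5-oxo-1,3-dioxolan-4-yl]-N-methoxy-N-methylacetamide | CC(C)(C)[C@@H]1O[C@@](CC(=O)N(C)OC)(CCC=C)C(=O)O1
F3 | step 7 | methyl (2R)-2-hydroxy-2-[2-(methoxy(methyl)amino)-2-oxoethyl]hex-5-enoate | C=CCC[C@@](CC(=O)N(C)OC)(C(=O)OC)O
F4 | step 7 | methyl (2R)-2-[(2-bromoprop-2-en-1-yl)oxy]-2-[2-(methoxy(methyl)amino)-2-oxoethyl]hex-5-enoate | C=CCC[C@@](CC(=O)N(C)OC)(C(=O)OC)OCC(Br)=C
F5 | step 7 | methyl (2R)-2-{[(5E)-7-{[tert-butyl(dimethyl)silyl]oxy}-6-methyl-2-methylidenehept-5-en-1-yl]oxy}-2-[2-(methoxy(methyl)amino)-2-oxoethyl]hex-5-enoate | C=CCC[C@@](CC(=O)N(C)OC)(C(=O)OC)OCC(=C)CC/C=C(\C)CO[Si](C)(C)C(C)(C)C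
F6 | step 14 | (2R)-6-[(3E)-5-{[tert-butyl(dimethyl)silyl]oxy}-4-methylpent-3-en-1-yl]-2-(2-oxoethyl)-2,3,4,7-tetrahydrooxepine-2-carboxylic acid | C/C(=C\CCC1=CCC[C@@](CC=O)(C(=O)O)OC1)CO[Si](C)(C)C(C)(C)C
F7 | step 14 | (2R)-2-{2-[2,5-bis(methoxymethoxy)phenyl]-2-hydroxyethyl}-6-[(3E)-5-{[tert-butyl(dimethyl)silyl]oxy}-4-methylpent-3-en-1-yl]-2,3,4,7-tetrahydrooxepine-2-carboxylic acid (carbinol epimers) | C/C(=C\CCC1=CCC[C@@](CC(O)c2cc(OCOC)ccc2OCOC)(C(=O)O)OC1)CO[Si](C)(C)C(C)(C)C
F8 | step 15 | 1,4-bis(oxan-2-yloxy)benzene | O(c1ccc(OC2CCCCO2)cc1)C1CCCCO1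
F9 | step 15 | [2,5-bis(oxan-2-yloxy)phenyl]lithium | [Li]c1cc(OC2CCCCO2)ccc1OC1CCCCO1
F10 | step 15 | (2R)-2-{2-[2,5-bis(oxan-2-yloxy)phenyl]-2-oxoethyl}-6-[(3E)-5-{[tert-butyl(dimethyl)silyl]oxy}-4-methylpent-3-en-1-yl]-2,3,4,7-tetrahydrooxepine-2-carboxylic acid | C/C(=C\CCC1=CCC[C@@](CC(=O)c2cc(OC3CCCCO3)ccc2OC2CCCCO2)(C(=O)O)OC1)CO[Si](C)(C)C(C)(C)C
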